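# The target by reductive alkyl-alkenylation of a ring A styrene: synthesis design

## The problem

The target (19) is an acyclic assembly of four benzene rings. It is a 1,7-diarylhept-1-ene (ring B on C1, ring C on C7) whose C5 is bonded to C4′ of a 2,4,6-trioxygenated ring A, which also carries a 4-hydroxycinnamoyl group (ring D) at C6′. Ring A is numbered here from the methoxy carbon C1′ through C2′ (H), C3′ (OH), C4′ and C5′ (OH) to C6′. No ring has to be formed, so the work lies in making the chain bonds C3–C4 and C5–C6 and the aryl ketone bond at C6′ in a workable order.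

The only stereocentre is C5 (R), a tertiary carbon carrying an aryl, an (E)-alkenyl and a plain alkyl group. Nothing else in the molecule can direct it, so its configuration has to come from a chiral catalyst, and both alkenes (C6=C7 and the enone) must be E.

Three features restrict the reagents:
- The 2′-hydroxychalcone closes to a flavanone with acid or unbuffered base.
- The free C3′ and C5′ hydroxyls can add to the C6=C7 styrene under acid, and ring A would stabilise a cation at C5, so any C5 electrophile would ionise and lose its configuration.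
- Five phenols have to be released at the end without acid.

Before acylation ring A is locally symmetric (C2′ and C6′ are interchangeable, as are C3′ and C5′), so late introduction of the cinnamoyl group raises no regiochemical question. The feature that makes a one-step assembly conceivable is C5 itself: a benzylic carbon that carries a radical well, with an unfunctionalised tail on one side (C4 to C1) and an sp2 carbon on the other (C6). This is the pattern left by addition of an alkyl radical to the terminal carbon of a ring A styrene followed by alkenylation of the benzylic radical.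

## Retrosynthesis

**19 from 18 (five O–Si bonds).** The last operation is the release of five phenols. Silyl ethers are chosen for all of them because buffered fluoride is the only deprotection that leaves the hydroxychalcone, the styrene and C5 alone; acetal or benzyl protection would need acid or hydrogen. The forward step must keep the liberated phenoxides protonated.

**18 from 13 and 15 (C6′–carbonyl bond, through 16 and 17).** The aryl ketone bond is cut to an arylmagnesium species 16, made from iodide 13, and the silylated cinnamaldehyde 15, with carbinol 17 oxidised afterwards. The neighbouring cuts are worse: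
- A Friedel–Crafts acylation needs acid.
- An aldol condensation on a ring A methyl ketone would put an acetyl group on ring A before the key step and destroy its local symmetry.

The cut removes nine carbons and returns ring A to the symmetric pattern. The forward reaction needs a metalated ring A that tolerates ortho silyloxy groups, which points to magnesium rather than lithium.

**13 from 12 (C6′–I bond).** The iodine goes in by electrophilic substitution on the trioxygenated ring of 12. C2′ and C6′ are equivalent, so only chemoselectivity (ring A against the C6=C7 alkene) is asked of the step.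

**12 from 4, 7 and 11 (C3–C4 and C5–C6 bonds).** This is the key disconnection. Cutting C5–C6 alone would need a C5 benzylic halide, which ring A would ionise. Cutting C4–C5 alone would need an allylic substitution at a very hindered carbon with a four-carbon organometallic. Cutting both C3–C4 and C5–C6 leads to three simple pieces: the ring A styrene 4, the 3-arylpropyl iodide 7 and the (E)-bromostyrene 11. The forward reaction is a nickel-catalysed reductive three-component coupling in which C5 exists only as a planar radical. It must place the alkyl group on C4 and the alkenyl group on C5, in that order, and set C5 under ligand control.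

**4 from 3, 2 and 1.** The styrene comes from aldehyde 3 by Wittig methylenation, 3 from the diphenol 2 by silylation, and 2 from commercial 2,4,6-trimethoxybenzaldehyde 1 by cleavage of the two ortho methyl ethers. The ortho selectivity rests on chelation to the aldehyde, which the para methoxy group cannot take part in.

**7, 11 and 15 from 5, 8 and 14.**
- Iodide 7 comes from the phenol 6 by silylation, and 6 from commercial 3-(4-hydroxyphenyl)propan-1-ol 5 by an Appel iodination. This order avoids having to distinguish the two hydroxyls in a silylation.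
- Bromide 11 comes from the silylated cinnamic acid 10 by bromodecarboxylation. Acid 10 comes from (E)-4-hydroxycinnamic acid 8 through the bis-silyl compound 9.
- Aldehyde 15 is the silyl ether of (E)-4-hydroxycinnamaldehyde 14.

## Roads not taken

**Alternative 1:** aryne plus enal to a 2H-chromene.
- **Cut:** the pyran ring of chromene A1 is opened retrosynthetically at C3′–O, C4′–C5 and O–C7, giving an aryne (from silyl triflate A2) and the enal A3.
- **Forward key step:** fluoride releases the 3-alkoxyaryne from A2. The carbonyl oxygen of A3 adds to the aryne carbon remote from the alkoxy group (C3′) and the aryl anion closes on the carbonyl carbon (C4′–C5). The benzoxete opens to a vinyl ortho-quinone methide, which closes by oxa-6π electrocyclisation (O–C7) to A1.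
- **Merits:** it needs no metal, belongs to a known reaction type, has its regiochemistry set by the alkoxy group, and joins two cheap partners.
- **Weak points:**
  - In A1, C5 is sp2, and the C1–C4 chain and ring B are still missing.
  - The stereocentre would have to come from a later enantioselective SN2′ opening of the racemising chromene by a 4-arylbutyl nucleophile at C5, with the C3′ phenoxide leaving. That dynamic kinetic process has no close precedent with unactivated alkyl nucleophiles.
  - The methoxymethyl ethers must be removed with acid, which the target does not tolerate well.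
  - A2 itself needs several steps.
- **Comparison:** its key step is better precedented than step 8, and that is a real advantage. But it only postpones the hard event, asymmetric C–C bond formation at C5, and still needs acylation at C6′. The chosen plan spends its one unproven step where two skeletal bonds and the stereocentre are made together, and it uses fluoride-labile groups throughout.

**Alternative 2:** ring A by cyclobutenone–siloxyalkyne benzannulation.
- **Cut:** ring A of A4 is cut at C4′–C5′, C2′–C3′ and C5′–C6′, giving 3-methoxycyclobutenone A5 and the chiral siloxyalkyne A6.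
- **Forward key step:** heating opens A5 to a vinylketene, which adds the alkyne in a [2+2] fashion. A second 4π opening and a 6π closure give, after tautomerisation, the resorcinol monosilyl ether A4 with C5 already attached.
- **Merits:** the benzannulation is a well-established reaction type, the substitution pattern of ring A is fixed by construction, and the stereocentre can be made beforehand by established asymmetric chemistry.
- **Weak points:**
  - The stereocentre has to be carried, as an α-vinyl α-branched ester, through strongly basic ynolate formation to A6 and then through heating. Both invite racemisation or alkene migration.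
  - A4 still lacks ring C (a cross-metathesis or Heck reaction on the vinyl group) and the cinnamoyl group.
  - The differentiation of the C3′ and C5′ oxygens that the method provides is not needed here.
- **Comparison:** the key step stands on firmer ground than step 8. The chosen plan sets against this its convergence (three branches of two or three steps meet in one operation), a shorter longest linear sequence, and the fact that C5 is never exposed to strong base. The fallback for step 8 borrows the logic of this alternative by making C5 first with a known method.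

**Alternative 3:** pyrone to acylphloroglucinol, in the manner of chalcone synthase.
- **Cut:** the C5′–C6′ bond of ring A in A7 is cut, leading back to the 2-pyrone A8.
- **Forward key step:** Mg(OMe)2 in methanol opens the lactone of A8 to a methyl ester. The magnesium-bound carbanion of the side-chain methylene (future C6′) acylates that ester carbon (future C5′), and aromatisation gives A7.
- **Merits:** it is biomimetic, brings the whole cinnamoyl unit in with the ring, and needs no late functionalisation or metalation of a hindered arene. In this respect it is better than steps 9, 11 and 12 of the chosen plan.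
- **Weak points:**
  - A7 carries a free hydroxyl at C1′, so one of two chelated ortho hydroxyls would have to be methylated selectively.
  - The methoxymethyl ethers again need acid.
  - C5 must already be in place on the pyrone, where it is vinylogously activated and exposed to methoxide.
  - A8 would take a long synthesis that includes its own asymmetric construction of C5.
- **Comparison:** the end game is shorter in C–C bond-forming steps, but the total is longer and two selectivity problems are left for the end. The chosen plan has an unprecedented key step but a symmetric ring A and a single, fluoride-based deprotection.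

Key step: step 8

Assumption: the sense of induction of the bis(oxazoline) ligand in step 8 cannot be assigned in advance. The route is written for the ligand antipode that delivers (R)-12; both antipodes derive from the two enantiomers of cis-1-amino-2-indanol. (E)-4-Hydroxycinnamaldehyde 14 is treated as a purchasable compound. TBS = tert-butyldimethylsilyl.

## Route

Step 1
Reactants: 1 2,4,6-trimethoxybenzaldehyde
Product: 2 2,6-dihydroxy-4-methoxybenzaldehyde
Conditions: AlCl3 (4 equiv), CH2Cl2, 0 °C to rt; cold dilute HCl
Reagents that add atoms: none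
Why: Chelation-controlled ether cleavage: AlCl3 held between the carbonyl oxygen and an ortho methoxy oxygen activates only the ortho methyl groups towards chloride, as in the usual preparation of 2,6-dihydroxybenzaldehydes from their dimethyl ethers; the para methoxy group cannot chelate and should stay.

Step 2
Reactants: 2 2,6-dihydroxy-4-methoxybenzaldehyde
Product: 3 2,6-bis(TBS-oxy)-4-methoxybenzaldehyde
Conditions: TBSCl (2.6 equiv), imidazole (5 equiv), DMAP (cat.), DMF, rt to 40 °C
Reagents that add atoms: tert-butyldimethylsilyl chloride, CC(C)(C)[Si](C)(C)Cl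
Why: Standard silylation of phenols; the hydrogen-bonded second hydroxyl reacts more slowly, hence the excess reagent, DMAP and mild warming.

Step 3
Reactants: 3 2,6-bis(TBS-oxy)-4-methoxybenzaldehyde
Product: 4 5-methoxy-1,3-bis(TBS-oxy)-2-vinylbenzene
Conditions: Ph3PCH3Br (1.3 equiv), KN(SiMe3)2 (1.2 equiv), THF, 0 °C; then 3, 0 °C to rt; Et3N-deactivated silica
Reagents that add atoms: methyltriphenylphosphonium bromide, C[P+](c1ccccc1)(c1ccccc1)c1ccccc1.[Br-]
Why: Wittig methylenation of a non-enolisable aldehyde; a slight deficit of amide base relative to the salt keeps free base away from the aryl silyl ethers, and the electron-rich styrene is kept away from acid.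

Step 4
Reactants: 5 3-(4-hydroxyphenyl)propan-1-ol
Product: 6 4-(3-iodopropyl)phenol
Conditions: PPh3, I2, imidazole, CH2Cl2, 0 °C to rt
Reagents that add atoms: iodine, II
Why: Appel iodination converts the primary alcohol; the phenol cannot be displaced at an sp2 carbon and is recovered on work-up, so no selective protection is needed.

Step 5
Reactants: 6 4-(3-iodopropyl)phenol
Product: 7 1-(3-iodopropyl)-4-(TBS-oxy)benzene
Conditions: TBSCl, imidazole, CH2Cl2, 0 °C to rt
Reagents that add atoms: tert-butyldimethylsilyl chloride, CC(C)(C)[Si](C)(C)Cl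
Why: Phenol silylation is fast at 0 °C, much faster than N-alkylation of imidazole by the primary iodide.

Step 6
Reactants: 8 (E)-4-hydroxycinnamic acid
Product: 10 (E)-3-[4-(TBS-oxy)phenyl]prop-2-enoic acid, via bis-silylated cinnamate 9 (not isolated)
Conditions: TBSCl (2.3 equiv), imidazole, DMF, rt; then THF/AcOH/H2O, rt
Reagents that add atoms: tert-butyldimethylsilyl chloride, CC(C)(C)[Si](C)(C)Cl
Why: Both acidic groups are silylated and the much more labile silyl ester is then hydrolysed selectively by aqueous acetic acid, leaving the aryl silyl ether.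

Step 7
Reactants: 10 (E)-3-[4-(TBS-oxy)phenyl]prop-2-enoic acid
Product: 11 (E)-1-(2-bromovinyl)-4-(TBS-oxy)benzene
Conditions: NBS (1.1 equiv), LiOAc (0.1 equiv), MeCN/H2O 97:3, rt
Reagents that add atoms: N-bromosuccinimide, O=C1CCC(=O)N1Br
Why: Catalytic Hunsdiecker-type bromodecarboxylation: the carboxylate attacks NBS-derived bromonium at the alkene of an electron-rich cinnamate and decarboxylative elimination gives the (E)-bromostyrene, a reaction that works best with para-oxygenated cinnamic acids.

Step 8
Reactants: 4 5-methoxy-1,3-bis(TBS-oxy)-2-vinylbenzene; 7 1-(3-iodopropyl)-4-(TBS-oxy)benzene; 11 (E)-1-(2-bromovinyl)-4-(TBS-oxy)benzene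
Product: 12 2-[(1E,3R)-1,7-bis(4-(TBS-oxy)phenyl)hept-1-en-3-yl]-1,3-bis(TBS-oxy)-5-methoxybenzene
Conditions: 4 (2.0 equiv), 7 (1.5 equiv), 11 (1.0 equiv), NiBr2(dme) (10 mol%), cyclopropane-bridged indane-fused bis(oxazoline) (12 mol%), Mn powder (3 equiv), NaI (0.5 equiv), DMA, 0 °C, slow addition of 7 and 11
Reagents that add atoms: none
Why: Proposed new method: zerovalent nickel formed from NiBr2(dme), the bis(oxazoline) and Mn adds oxidatively to 11 to give an (E)-alkenylnickel bromide while a monovalent nickel halide abstracts iodine from 7; the 3-arylpropyl radical adds to the unsubstituted terminus of styrene 4 (C3–C4 bond), the C5 benzylic radical is captured by the alkenylnickel species, and the resulting trivalent nickel intermediate forms the C5–C6 bond by reductive elimination, Mn returning nickel to the low-valent state. The closest known reaction types are nickel-catalysed asymmetric reductive three-component alkyl-arylation and alkyl-alkenylation of alkenes with tertiary or fluorinated alkyl halides and the enantioconvergent nickel-catalysed reductive coupling of secondary benzylic chlorides with alkenyl bromides with this ligand class; new here are a primary unactivated iodide as radical source and an electron-rich, doubly ortho-substituted styrene as acceptor. No ring closes. The one new stereocentre, C5, is set by the catalyst: the benzylic radical is planar and its capture at nickel is reversible, so the chiral ligand decides the configuration at reductive elimination, and the ligand antipode is chosen to give R. Three selectivities are needed: the order of assembly (radical addition to 4 before capture at nickel), served by the excess and high concentration of 4, a modest nickel loading and slow addition of the two halides; regiochemistry, secured because only the benzylic radical can form; and alkene geometry, kept because alkenylnickel species hold their configuration at 0 °C. The two ortho silyloxy groups should slow dimerisation and oligomerisation of the benzylic radical more than its capture, and the radical path avoids the C5 cation that ring A would stabilise.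

Step 9
Reactants: 12 2-[(1E,3R)-1,7-bis(4-(TBS-oxy)phenyl)hept-1-en-3-yl]-1,3-bis(TBS-oxy)-5-methoxybenzene
Product: 13 2-[(1E,3R)-1,7-bis(4-(TBS-oxy)phenyl)hept-1-en-3-yl]-1,3-bis(TBS-oxy)-4-iodo-5-methoxybenzene
Conditions: NIS (1.05 equiv), NaHCO3 (solid), MeCN/CH2Cl2, 0 °C to rt, dark
Reagents that add atoms: N-iodosuccinimide, O=C1CCC(=O)N1I
Why: Electrophilic aromatic iodination: C2′ and C6′ are equivalent and each is ortho or para to three oxygen donors, so ring A should react ahead of the disubstituted styrene alkene and the mono-oxygenated rings; one equivalent of NIS without acid limits a second iodination.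

Step 10
Reactants: 14 (E)-3-(4-hydroxyphenyl)prop-2-enal
Product: 15 (E)-3-[4-(TBS-oxy)phenyl]prop-2-enal
Conditions: TBSCl, imidazole, CH2Cl2, rt
Reagents that add atoms: tert-butyldimethylsilyl chloride, CC(C)(C)[Si](C)(C)Cl
Why: Routine phenol silylation; the enal is untouched.

Step 11
Reactants: 13 2-[(1E,3R)-1,7-bis(4-(TBS-oxy)phenyl)hept-1-en-3-yl]-1,3-bis(TBS-oxy)-4-iodo-5-methoxybenzene; 15 (E)-3-[4-(TBS-oxy)phenyl]prop-2-enal
Product: 17 (2E)-1-{3-[(1E,3R)-1,7-bis(4-(TBS-oxy)phenyl)hept-1-en-3-yl]-2,4-bis(TBS-oxy)-6-methoxyphenyl}-3-[4-(TBS-oxy)phenyl]prop-2-en-1-ol (both epimers at the carbinol carbon), via arylmagnesium chloride 16 (not isolated)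
Conditions: iPrMgCl·LiCl (1.2 equiv), THF, −20 to 0 °C; then 15 (1.3 equiv), −40 °C; aq. NH4Cl at −40 °C
Reagents that add atoms: none
Why: Iodine–magnesium exchange with the LiCl-activated isopropyl Grignard reagent is the standard way to metalate functionalised aryl iodides; the arylmagnesium species, unlike an aryllithium, should not undergo retro-Brook silyl migration from the neighbouring oxygen, and it adds 1,2 to the enal. The carbinol centre forms as both epimers, which does not matter because it is oxidised in step 12; C5 is not acidic enough to be touched.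

Step 12
Reactants: 17 (2E)-1-{3-[(1E,3R)-1,7-bis(4-(TBS-oxy)phenyl)hept-1-en-3-yl]-2,4-bis(TBS-oxy)-6-methoxyphenyl}-3-[4-(TBS-oxy)phenyl]prop-2-en-1-ol
Product: 18 (2E)-1-{3-[(1E,3R)-1,7-bis(4-(TBS-oxy)phenyl)hept-1-en-3-yl]-2,4-bis(TBS-oxy)-6-methoxyphenyl}-3-[4-(TBS-oxy)phenyl]prop-2-en-1-one
Conditions: activated MnO2 (excess), CH2Cl2, rt
Reagents that add atoms: none
Why: MnO2 oxidises alcohols that are both allylic and benzylic under neutral heterogeneous conditions; silyl ethers, the styrene and C5 are not affected.

Step 13
Reactants: 18 (2E)-1-{3-[(1E,3R)-1,7-bis(4-(TBS-oxy)phenyl)hept-1-en-3-yl]-2,4-bis(TBS-oxy)-6-methoxyphenyl}-3-[4-(TBS-oxy)phenyl]prop-2-en-1-one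
Product: 19 (2E)-1-{3-[(1E,3R)-1,7-bis(4-hydroxyphenyl)hept-1-en-3-yl]-2,4-dihydroxy-6-methoxyphenyl}-3-(4-hydroxyphenyl)prop-2-en-1-one
Conditions: Bu4NF (7 equiv), AcOH (7 equiv), THF, 0 °C to rt
Reagents that add atoms: none
Why: Fluoride cleaves aryl silyl ethers quickly; buffering with acetic acid keeps the liberated phenoxides protonated so that the C5′ oxygen does not add to the enone (flavanone closure), and C5 sees neither strong base nor acid.

## Compound list

1 | 2,4,6-trimethoxybenzaldehyde | COc1cc(OC)c(C=O)c(OC)c1 | starting material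
2 | 2,6-dihydroxy-4-methoxybenzaldehyde | COc1cc(O)c(C=O)c(O)c1 | intermediate
3 | 2,6-bis(tert-butyldimethylsilyloxy)-4-methoxybenzaldehyde | COc1cc(O[Si](C)(C)C(C)(C)C)c(C=O)c(O[Si](C)(C)C(C)(C)C)c1 | intermediate
4 | 5-methoxy-1,3-bis(tert-butyldimethylsilyloxy)-2-vinylbenzene | C=Cc1c(O[Si](C)(C)C(C)(C)C)cc(OC)cc1O[Si](C)(C)C(C)(C)C | intermediate
5 | 3-(4-hydroxyphenyl)propan-1-ol | OCCCc1ccc(O)cc1 | starting material
6 | 4-(3-iodopropyl)phenol | ICCCc1ccc(O)cc1 | intermediate
7 | 1-(3-iodopropyl)-4-(tert-butyldimethylsilyloxy)benzene | ICCCc1ccc(O[Si](C)(C)C(C)(C)C)cc1 | intermediate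
8 | (E)-4-hydroxycinnamic acid | OC(=O)/C=C/c1ccc(O)cc1 | starting material
9 | tert-butyldimethylsilyl (E)-3-[4-(tert-butyldimethylsilyloxy)phenyl]prop-2-enoate | CC(C)(C)[Si](C)(C)OC(=O)/C=C/c1ccc(O[Si](C)(C)C(C)(C)C)cc1 | intermediate
10 | (E)-3-[4-(tert-butyldimethylsilyloxy)phenyl]prop-2-enoic acid | OC(=O)/C=C/c1ccc(O[Si](C)(C)C(C)(C)C)cc1 | intermediate
11 | (E)-1-(2-bromovinyl)-4-(tert-butyldimethylsilyloxy)benzene | Br/C=C/c1ccc(O[Si](C)(C)C(C)(C)C)cc1 | intermediate
12 | 2-[(1E,3R)-1,7-bis(4-(tert-butyldimethylsilyloxy)phenyl)hept-1-en-3-yl]-1,3-bis(tert-butyldimethylsilyloxy)-5-methoxybenzene | COc1cc(O[Si](C)(C)C(C)(C)C)c([C@@H](/C=C/c2ccc(O[Si](C)(C)C(C)(C)C)cc2)CCCCc2ccc(O[Si](C)(C)C(C)(C)C)cc2)c(O[Si](C)(C)C(C)(C)C)c1 | intermediate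
13 | 2-[(1E,3R)-1,7-bis(4-(tert-butyldimethylsilyloxy)phenyl)hept-1-en-3-yl]-1,3-bis(tert-butyldimethylsilyloxy)-4-iodo-5-methoxybenzene | COc1cc(O[Si](C)(C)C(C)(C)C)c([C@@H](/C=C/c2ccc(O[Si](C)(C)C(C)(C)C)cc2)CCCCc2ccc(O[Si](C)(C)C(C)(C)C)cc2)c(O[Si](C)(C)C(C)(C)C)c1I | intermediate
14 | (E)-3-(4-hydroxyphenyl)prop-2-enal | O=C/C=C/c1ccc(O)cc1 | starting material
15 | (E)-3-[4-(tert-butyldimethylsilyloxy)phenyl]prop-2-enal | O=C/C=C/c1ccc(O[Si](C)(C)C(C)(C)C)cc1 | intermediate
16 | {3-[(1E,3R)-1,7-bis(4-(tert-butyldimethylsilyloxy)phenyl)hept-1-en-3-yl]-2,4-bis(tert-butyldimethylsilyloxy)-6-methoxyphenyl}magnesium chloride | COc1cc(O[Si](C)(C)C(C)(C)C)c([C@@H](/C=C/c2ccc(O[Si](C)(C)C(C)(C)C)cc2)CCCCc2ccc(O[Si](C)(C)C(C)(C)C)cc2)c(O[Si](C)(C)C(C)(C)C)c1[Mg]Cl | intermediate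
17 | (2E)-1-{3-[(1E,3R)-1,7-bis(4-(tert-butyldimethylsilyloxy)phenyl)hept-1-en-3-yl]-2,4-bis(tert-butyldimethylsilyloxy)-6-methoxyphenyl}-3-[4-(tert-butyldimethylsilyloxy)phenyl]prop-2-en-1-ol, both carbinol epimers | COc1cc(O[Si](C)(C)C(C)(C)C)c([C@@H](/C=C/c2ccc(O[Si](C)(C)C(C)(C)C)cc2)CCCCc2ccc(O[Si](C)(C)C(C)(C)C)cc2)c(O[Si](C)(C)C(C)(C)C)c1C(O)/C=C/c1ccc(O[Si](C)(C)C(C)(C)C)cc1 | intermediate
18 | (2E)-1-{3-[(1E,3R)-1,7-bis(4-(tert-butyldimethylsilyloxy)phenyl)hept-1-en-3-yl]-2,4-bis(tert-butyldimethylsilyloxy)-6-methoxyphenyl}-3-[4-(tert-butyldimethylsilyloxy)phenyl]prop-2-en-1-one | COc1cc(O[Si](C)(C)C(C)(C)C)c([C@@H](/C=C/c2ccc(O[Si](C)(C)C(C)(C)C)cc2)CCCCc2ccc(O[Si](C)(C)C(C)(C)C)cc2)c(O[Si](C)(C)C(C)(C)C)c1C(=O)/C=C/c1ccc(O[Si](C)(C)C(C)(C)C)cc1 | intermediate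
19 | (2E)-1-{3-[(1E,3R)-1,7-bis(4-hydroxyphenyl)hept-1-en-3-yl]-2,4-dihydroxy-6-methoxyphenyl}-3-(4-hydroxyphenyl)prop-2-en-1-one | COc1cc(O)c([C@@H](/C=C/c2ccc(O)cc2)CCCCc2ccc(O)cc2)c(O)c1C(=O)/C=C/c1ccc(O)cc1 | target

## Step count and risk

Total: 13 steps. Longest linear sequence: 8 steps (1, 2, 3, 8, 9, 11, 12, 13).

**Step 8 (key step, new method).** What may go wrong:
- Direct coupling of the primary radical with the alkenylnickel species may outrun its addition to the twisted, electron-rich styrene.
- Capture of the doubly ortho-substituted benzylic radical may be slow or poorly enantioselective.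
- The bromide may homocouple, or the benzylnickel intermediate may undergo β-hydride elimination.

The fallback uses known chemistry, sets out from aldehyde 3 and returns at 12.
- Horner–Wadsworth–Emmons olefination of 3 (triethyl phosphonoacetate, LiCl, DBU, MeCN) should give ethyl (E)-3-[2,6-bis(TBS-oxy)-4-methoxyphenyl]prop-2-enoate F1.
- iBu2AlH reduces it to (E)-3-[2,6-bis(TBS-oxy)-4-methoxyphenyl]prop-2-en-1-ol F2.
- MsCl, LiCl and 2,4,6-collidine convert F2 into (E)-2-(3-chloroprop-1-enyl)-1,3-bis(TBS-oxy)-5-methoxybenzene F3, used crude.
- The nucleophile comes from commercial 4-(4-methoxyphenyl)butan-1-ol: 48% HBr at reflux gives 4-(4-bromobutyl)phenol F4, TBSCl/imidazole gives 1-(4-bromobutyl)-4-(TBS-oxy)benzene F5, and Mg in THF gives {4-[4-(TBS-oxy)phenyl]butyl}magnesium bromide F6.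
- Copper-catalysed enantioselective SN2′ allylic alkylation of F3 with F6 (copper thiophene-2-carboxylate (CuTC), chiral phosphoramidite, CH2Cl2, −78 °C) gives the branched alkene 1,3-bis(TBS-oxy)-5-methoxy-2-{(3R)-7-[4-(TBS-oxy)phenyl]hept-1-en-3-yl}benzene F7.
- Cross-metathesis of F7 with commercial 4-(tert-butyldimethylsilyloxy)styrene (second-generation Grubbs catalyst, CH2Cl2, 40 °C) installs ring C with E geometry and gives 12.

**Step 9.** What may go wrong:
- Iodonium attack on the C6=C7 alkene may compete, with participation of a neighbouring silyloxy oxygen (iodoetherification with loss of silyl).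
- Substitution at the position shielded by the silyl group may be slow.
- A second iodination may occur.

The fallback sets out from 12 and returns at 17. Vilsmeier–Haack formylation of 12 with preformed (chloromethylene)dimethyliminium chloride (MeCN, 0 °C; aq. NaOAc) gives 3-[(1E,3R)-1,7-bis(4-(TBS-oxy)phenyl)hept-1-en-3-yl]-2,4-bis(TBS-oxy)-6-methoxybenzaldehyde F8. Bromide 11 is converted with t-BuLi (2 equiv, Et2O/THF, −78 °C) into (E)-{2-[4-(TBS-oxy)phenyl]ethenyl}lithium F9, which adds to F8 to give 17. The polarity of the ketone bond construction is thus reversed and no halonium ion is involved.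

**Step 11.** What may go wrong:
- The exchange on the hindered, electron-rich iodide may be incomplete, followed by protonation on work-up.
- The Grignard reagent may add in conjugate fashion.
- A silyl group may migrate from the C5′ oxygen to the new alkoxide.

The fallback sets out from 13 and returns at 18, bypassing 16 and 17. Miyaura borylation of 11 (B2pin2, PdCl2(dppf), KOPh, toluene, 50 °C) gives (E)-2-{2-[4-(TBS-oxy)phenyl]ethenyl}-4,4,5,5-tetramethyl-1,3,2-dioxaborolane F10. Carbonylative Suzuki–Miyaura coupling of 13 with F10 (CO, 1 atm, Pd(PPh3)4, K2CO3, anisole, 80 °C) gives 18 directly.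

**Step 12.** What may go wrong:
- The doubly activated carbinol may ionise on handling.
- The oxidation may be sluggish at the crowded centre.

The fallback sets out from 13 (through 16) and returns at 18, without a carbinol. Acid 10 is converted with carbonyldiimidazole and MeNHOMe·HCl into (E)-N-methoxy-N-methyl-3-[4-(TBS-oxy)phenyl]prop-2-enamide F11, and 16 is acylated by F11 (THF, 0 °C to rt) to give 18 after aqueous NH4Cl.

## Further compounds

F1 | step 8 | ethyl (E)-3-[2,6-bis(tert-butyldimethylsilyloxy)-4-methoxyphenyl]prop-2-enoate | CCOC(=O)/C=C/c1c(O[Si](C)(C)C(C)(C)C)cc(OC)cc1O[Si](C)(C)C(C)(C)C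
F2 | step 8 | (E)-3-[2,6-bis(tert-butyldimethylsilyloxy)-4-methoxyphenyl]prop-2-en-1-ol | OC/C=C/c1c(O[Si](C)(C)C(C)(C)C)cc(OC)cc1O[Si](C)(C)C(C)(C)C
F3 | step 8 | (E)-2-(3-chloroprop-1-enyl)-1,3-bis(tert-butyldimethylsilyloxy)-5-methoxybenzene | ClC/C=C/c1c(O[Si](C)(C)C(C)(C)C)cc(OC)cc1O[Si](C)(C)C(C)(C)C
F4 | step 8 | 4-(4-bromobutyl)phenol | BrCCCCc1ccc(O)cc1
F5 | step 8 | 1-(4-bromobutyl)-4-(tert-butyldimethylsilyloxy)benzene | BrCCCCc1ccc(O[Si](C)(C)C(C)(C)C)cc1
F6 | step 8 | {4-[4-(tert-butyldimethylsilyloxy)phenyl]butyl}magnesium bromide | Br[Mg]CCCCc1ccc(O[Si](C)(C)C(C)(C)C)cc1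
F7 | step 8 | 1,3-bis(tert-butyldimethylsilyloxy)-5-methoxy-2-{(3R)-7-[4-(tert-butyldimethylsilyloxy)phenyl]hept-1-en-3-yl}benzene | COc1cc(O[Si](C)(C)C(C)(C)C)c([C@@H](C=C)CCCCc2ccc(O[Si](C)(C)C(C)(C)C)cc2)c(O[Si](C)(C)C(C)(C)C)c1
F8 | step 9 | 3-[(1E,3R)-1,7-bis(4-(tert-butyldimethylsilyloxy)phenyl)hept-1-en-3-yl]-2,4-bis(tert-butyldimethylsilyloxy)-6-methoxybenzaldehyde | COc1cc(O[Si](C)(C)C(C)(C)C)c([C@@H](/C=C/c2ccc(O[Si](C)(C)C(C)(C)C)cc2)CCCCc2ccc(O[Si](C)(C)C(C)(C)C)cc2)c(O[Si](C)(C)C(C)(C)C)c1C=O
F9 | step 9 | (E)-{2-[4-(tert-butyldimethylsilyloxy)phenyl]ethenyl}lithium | [Li]/C=C/c1ccc(O[Si](C)(C)C(C)(C)C)cc1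
F10 | step 11 | (E)-2-{2-[4-(tert-butyldimethylsilyloxy)phenyl]ethenyl}-4,4,5,5-tetramethyl-1,3,2-dioxaborolane | CC1(C)OB(/C=C/c2ccc(O[Si](C)(C)C(C)(C)C)cc2)OC1(C)C
F11 | step 12 | (E)-N-methoxy-N-methyl-3-[4-(tert-butyldimethylsilyloxy)phenyl]prop-2-enamide | CON(C)C(=O)/C=C/c1ccc(O[Si](C)(C)C(C)(C)C)cc1
A1 | alternative 1 | 7-methoxy-5-(methoxymethoxy)-2-[4-(methoxymethoxy)phenyl]-2H-chromene (racemic) | COc1cc(OCOC)c2C=CC(c3ccc(OCOC)cc3)Oc2c1
A2 | alternative 1 | 5-methoxy-3-(methoxymethoxy)-2-(trimethylsilyl)phenyl trifluoromethanesulfonate | COc1cc(OCOC)c([Si](C)(C)C)c(OS(=O)(=O)C(F)(F)F)c1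
A3 | alternative 1 | (E)-3-[4-(methoxymethoxy)phenyl]prop-2-enal | O=C/C=C/c1ccc(OCOC)cc1
A4 | alternative 2 | 5-methoxy-3-(triisopropylsilyloxy)-2-{(3R)-7-[4-(triisopropylsilyloxy)phenyl]hept-1-en-3-yl}phenol | COc1cc(O[Si](C(C)C)(C(C)C)C(C)C)c([C@@H](C=C)CCCCc2ccc(O[Si](C(C)C)(C(C)C)C(C)C)cc2)c(O)c1
A5 | alternative 2 | 3-methoxycyclobut-2-en-1-one | COC1=CC(=O)C1
A6 | alternative 2 | triisopropyl{[(3R)-3-vinyl-7-(4-(triisopropylsilyloxy)phenyl)hept-1-yn-1-yl]oxy}silane | CC(C)[Si](C(C)C)(C(C)C)OC#C[C@@H](C=C)CCCCc1ccc(O[Si](C(C)C)(C(C)C)C(C)C)cc1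
A7 | alternative 3 | (2E)-1-{3-[(1E,3R)-1,7-bis(4-(methoxymethoxy)phenyl)hept-1-en-3-yl]-2,6-dihydroxy-4-(methoxymethoxy)phenyl}-3-[4-(methoxymethoxy)phenyl]prop-2-en-1-one | O=C(/C=C/c1ccc(OCOC)cc1)c1c(O)cc(OCOC)c([C@@H](/C=C/c2ccc(OCOC)cc2)CCCCc2ccc(OCOC)cc2)c1O
A8 | alternative 3 | 3-[(1E,3R)-1,7-bis(4-(methoxymethoxy)phenyl)hept-1-en-3-yl]-4-(methoxymethoxy)-6-[(3E)-4-(4-(methoxymethoxy)phenyl)-2-oxobut-3-en-1-yl]-2H-pyran-2-one | O=C(/C=C/c1ccc(OCOC)cc1)CC1=CC(OCOC)=C([C@@H](/C=C/c2ccc(OCOC)cc2)CCCCc2ccc(OCOC)cc2)C(=O)O1
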